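## Retrosynthetic overview

1. The butenolide is the only ring made (the furan is bought) and is closed last by Dieckmann condensation of an α-propanoyloxy ester; its C5 comes from methyl (S)-glycidate opened by a Z-alkenyl metal.
2. The Z-trisubstituted alkene comes from a (Z)-2-iodoalkene made by an α-iodo Wittig reaction on a one-carbon-homologated aldehyde.
3. Key step: Johnson–Claisen [3,3] rearrangement of an (E,4R)-allylic alcohol forms the C–C bond at the methyl-bearing carbon and the E-alkene, and transfers chirality from O to C.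
4. The allylic alcohol is built by two chelation-controlled additions steered by the methoxy-bearing carbon, which is the α-carbon of O-benzyl-L-serine: furylpropyl Grignard to a methyl ketone, then E-propenyl Grignard to the α-methoxy aldehyde.
5. The furylpropyl unit comes from 3-bromofuran and oxetane.

Assumption: compounds 1, 2, 6, 16 and 26 are bought (26 is the commercial, D-serine-derived glycidate); the target is taken exactly as drawn (all four stereocentres S, 2'Z, 7'E).

## Route

Step 1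
Reactants: 1 3-bromofuran; 2 oxetane
Product: 4 3-(furan-3-yl)propan-1-ol, via furan-3-yllithium 3 (not isolated)
Conditions: n-BuLi, THF, −78 °C; then 2, BF3·OEt2, −78 °C; H2O
Reagents that add atoms: none
Why: Bromine–lithium exchange gives the 3-lithiofuran, which is configurationally stable at −78 °C and opens BF3-activated oxetane by SN2 ring opening to install the three-carbon tether.

Step 2
Reactants: 4 3-(furan-3-yl)propan-1-ol
Product: 5 3-(3-bromopropyl)furan
Conditions: CBr4, PPh3, CH2Cl2, 0 °C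
Reagents that add atoms: carbon tetrabromide, BrC(Br)(Br)Br
Why: Appel bromination converts the primary alcohol into the bromide under neutral conditions that leave the furan untouched.

Step 3
Reactants: 6 O-benzyl-L-serine
Product: 7 (2S)-3-(benzyloxy)-2-hydroxypropanoic acid
Conditions: NaNO2, 1 M H2SO4 (aq), 0 °C → rt
Reagents that add atoms: water, O
Why: Diazotisation of the α-amino acid runs through an α-lactone (double inversion), so water replaces nitrogen with overall retention and the serine stereocentre becomes the future methoxy-bearing carbon.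

Step 4
Reactants: 7 (2S)-3-(benzyloxy)-2-hydroxypropanoic acid
Product: 8 methyl (2S)-3-(benzyloxy)-2-methoxypropanoate
Conditions: Ag2O, MeI, MeCN, rt, dark
Reagents that add atoms: iodomethane, IC
Why: Purdie methylation alkylates both the acid and the secondary hydroxyl without a strong base, so the α-centre is not enolised and benzyloxide is not eliminated.

Step 5
Reactants: 8 methyl (2S)-3-(benzyloxy)-2-methoxypropanoate
Product: 10 (3S)-4-(benzyloxy)-3-methoxybutan-2-one, via Weinreb amide 9 (not isolated)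
Conditions: MeNH(OMe)·HCl, iPrMgCl, THF, −20 °C; then MeMgCl, 0 °C; aq. HCl
Reagents that add atoms: methylmagnesium chloride, C[Mg]Cl
Why: The magnesium amide turns the ester into the Weinreb amide, whose chelated tetrahedral adduct with MeMgCl releases the methyl ketone only on work-up (Weinreb ketone synthesis), so there is no over-addition and no epimerisation.

Step 6
Reactants: 10 (3S)-4-(benzyloxy)-3-methoxybutan-2-one; 5 3-(3-bromopropyl)furan
Product: 13 {[(2S,3S)-1-(benzyloxy)-6-(furan-3-yl)-2-methoxy-3-methylhexan-3-yl]oxy}triethylsilane, via Grignard reagent 11 (not isolated), via magnesium alkoxide 12 (not isolated)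
Conditions: Mg, THF, rt (5 → 11); add to 10, THF, −78 °C; then Et3SiOTf, −78 → 0 °C
Reagents that add atoms: triethylsilyl trifluoromethanesulfonate, CC[Si](CC)(CC)OS(=O)(=O)C(F)(F)F
Why: Cram-chelate-controlled Grignard addition, in which Mg bridges the ketone and α-methoxy oxygens and the alkyl group enters from the face of the α-hydrogen, sets the (S) tertiary carbinol, which is trapped in the pot as its Et3Si ether.

Step 7
Reactants: 13 {[(2S,3S)-1-(benzyloxy)-6-(furan-3-yl)-2-methoxy-3-methylhexan-3-yl]oxy}triethylsilane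
Product: 14 (2S,3S)-6-(furan-3-yl)-2-methoxy-3-methyl-3-[(triethylsilyl)oxy]hexan-1-ol
Conditions: Li, 4,4'-di-tert-butylbiphenyl (cat.), THF, −78 °C; then H2O
Reagents that add atoms: none
Why: Arene-catalysed reductive lithiation cleaves only the benzylic C–O bond, while the furan, methyl ether and silyl ether are not reduced at −78 °C.

Step 8
Reactants: 14 (2S,3S)-6-(furan-3-yl)-2-methoxy-3-methyl-3-[(triethylsilyl)oxy]hexan-1-ol
Product: 15 (2R,3S)-6-(furan-3-yl)-2-methoxy-3-methyl-3-[(triethylsilyl)oxy]hexanal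
Conditions: Dess–Martin periodinane, pyridine, CH2Cl2, 0 °C → rt
Reagents that add atoms: none
Why: Dess–Martin oxidation stops at the aldehyde under buffered non-basic conditions, so the α-methoxy centre is not epimerised (the descriptor changes only because of CIP priorities).

Step 9
Reactants: 15 (2R,3S)-6-(furan-3-yl)-2-methoxy-3-methyl-3-[(triethylsilyl)oxy]hexanal; 16 (E)-1-bromoprop-1-ene
Product: 19 (2E,4R,5S,6S)-9-(furan-3-yl)-5-methoxy-6-methyl-6-[(triethylsilyl)oxy]non-2-en-4-ol, via (E)-prop-1-enyllithium 17 (not isolated), via (E)-prop-1-enylmagnesium bromide 18 (not isolated)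
Conditions: 16, t-BuLi (2 equiv), Et2O, −78 °C; MgBr2·OEt2; then 15 pre-mixed with MgBr2·OEt2, CH2Cl2, −78 °C; H2O
Reagents that add atoms: none
Why: Stereoretentive Br–Li exchange gives the E-alkenyl metal, and its Cram-chelate-controlled addition to the MgBr2-bound α-methoxy aldehyde from the face of the α-hydrogen gives the syn (4R) carbinol with the E-alkene intact.

Step 10
Reactants: 19 (2E,4R,5S,6S)-9-(furan-3-yl)-5-methoxy-6-methyl-6-[(triethylsilyl)oxy]non-2-en-4-ol
Product: 21 ethyl (3S,4E,6S,7S)-10-(furan-3-yl)-6-methoxy-3,7-dimethyl-7-[(triethylsilyl)oxy]dec-4-enoate, via ketene acetal 20 (not isolated)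
Conditions: MeC(OEt)3, EtCO2H (cat.), xylene, 140 °C, EtOH distilled off
Reagents that add atoms: triethyl orthoacetate, CCOC(C)(OCC)OCC
Why: Johnson orthoester Claisen [3,3]-sigmatropic rearrangement through a chair transition state with the bulky C5 substituent equatorial forms the new C–C bond suprafacially, so the (4R) carbinol is translated into the (3S) methyl stereocentre and the E-alkene.

Step 11
Reactants: 21 ethyl (3S,4E,6S,7S)-10-(furan-3-yl)-6-methoxy-3,7-dimethyl-7-[(triethylsilyl)oxy]dec-4-enoate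
Product: 23 3-{(4S,5S,6E,8S)-5,11-dimethoxy-4,8-dimethyl-4-[(triethylsilyl)oxy]undeca-6,10-dien-1-yl}furan (10E/10Z mixture), via aldehyde 22 (not isolated)
Conditions: iBu2AlH, CH2Cl2, −78 °C; then Ph3P=CHOMe (from MeOCH2PPh3Cl, KN(SiMe3)2, THF), −78 °C → rt
Reagents that add atoms: (methoxymethyl)triphenylphosphonium chloride, COC[P+](c1ccccc1)(c1ccccc1)c1ccccc1.[Cl-]
Why: Half-reduction of the ester to its aluminium hemiacetal followed by Wittig olefination in the same pot gives the one-carbon-homologated enol ether without handling the aldehyde.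

Step 12
Reactants: 23 3-{(4S,5S,6E,8S)-5,11-dimethoxy-4,8-dimethyl-4-[(triethylsilyl)oxy]undeca-6,10-dien-1-yl}furan
Product: 24 (4S,5E,7S,8S)-11-(furan-3-yl)-8-hydroxy-7-methoxy-4,8-dimethylundec-5-enal
Conditions: 1 M HCl, THF, rt
Reagents that add atoms: water, O
Why: Dilute aqueous acid hydrolyses the enol ether to the homologated aldehyde and removes the Et3Si group in the same operation, while the furan and allylic methyl ether tolerate these conditions.

Step 13
Reactants: 24 (4S,5E,7S,8S)-11-(furan-3-yl)-8-hydroxy-7-methoxy-4,8-dimethylundec-5-enal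
Product: 25 (4S,5S,6E,8S,11Z)-1-(furan-3-yl)-12-iodo-5-methoxy-4,8-dimethyltrideca-6,11-dien-4-ol
Conditions: EtPPh3I, n-BuLi, THF; I2, −78 °C; NaN(SiMe3)2, −20 °C; then 24, −78 → −20 °C
Reagents that add atoms: ethyltriphenylphosphonium iodide, CC[P+](c1ccccc1)(c1ccccc1)c1ccccc1.[I-]; iodine, [I][I]
Why: Stork–Zhao-type Wittig reaction of the α-iodo ylide with the aldehyde gives the (Z)-2-iodoalkene (iodine cis to the chain) under kinetic control, which fixes the geometry of the trisubstituted alkene.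

Step 14
Reactants: 25 (4S,5S,6E,8S,11Z)-1-(furan-3-yl)-12-iodo-5-methoxy-4,8-dimethyltrideca-6,11-dien-4-ol; 26 methyl (2S)-oxirane-2-carboxylate
Product: 29 methyl (2S,4Z,8S,9E,11S,12S)-15-(furan-3-yl)-2,12-dihydroxy-11-methoxy-4,8,12-trimethylpentadeca-4,9-dienoate, via vinyllithium 27 (not isolated), via vinylmagnesium bromide 28 (not isolated)
Conditions: t-BuLi (3 equiv), Et2O, −78 °C; MgBr2·OEt2; then 26, CuBr·SMe2 (20 mol %), THF, −40 → −20 °C; H2O
Reagents that add atoms: none
Why: Iodine–lithium exchange and transmetallation retain the alkene geometry, and the copper-catalysed alkenyl Grignard opens the epoxide at its CH2 terminus (SN2), so the glycidate stereocentre is carried unchanged into the (2S) α-hydroxy ester.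

Step 15
Reactants: 29 methyl (2S,4Z,8S,9E,11S,12S)-15-(furan-3-yl)-2,12-dihydroxy-11-methoxy-4,8,12-trimethylpentadeca-4,9-dienoate
Product: 30 methyl (2S,4Z,8S,9E,11S,12S)-15-(furan-3-yl)-12-hydroxy-11-methoxy-4,8,12-trimethyl-2-(propanoyloxy)pentadeca-4,9-dienoate
Conditions: (EtCO)2O, pyridine, DMAP (cat.), CH2Cl2, 0 °C
Reagents that add atoms: propanoic anhydride, CCC(=O)OC(=O)CC
Why: Nucleophilic acyl substitution at the unhindered secondary α-hydroxyl is far faster than at the tertiary alcohol, giving the Dieckmann precursor selectively.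

Step 16
Reactants: 30 methyl (2S,4Z,8S,9E,11S,12S)-15-(furan-3-yl)-12-hydroxy-11-methoxy-4,8,12-trimethyl-2-(propanoyloxy)pentadeca-4,9-dienoate
Product: 31 (5S)-5-[(2Z,6S,7E,9S,10S)-13-(furan-3-yl)-10-hydroxy-9-methoxy-2,6,10-trimethyltrideca-2,7-dien-1-yl]-4-hydroxy-3-methylfuran-2(5H)-one
Conditions: LiN(SiMe3)2 (3.5 equiv), THF, −78 → 0 °C; then 1 M HCl
Reagents that add atoms: none
Why: Kinetic deprotonation of the propanoate CH2 and Dieckmann condensation onto the methyl ester close the 3-methyltetronic acid, and at −78 °C the C5 hydrogen is not removed, so the (S) centre is kept.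

## Compound list

1 | 3-bromofuran | Brc1ccoc1 | starting material
2 | oxetane | C1COC1 | starting material
3 | furan-3-yllithium | [Li]c1ccoc1 | intermediate
4 | 3-(furan-3-yl)propan-1-ol | OCCCc1ccoc1 | intermediate
5 | 3-(3-bromopropyl)furan | BrCCCc1ccoc1 | intermediate
6 | O-benzyl-L-serine | N[C@@H](COCc1ccccc1)C(=O)O | starting material
7 | (2S)-3-(benzyloxy)-2-hydroxypropanoic acid | O[C@@H](COCc1ccccc1)C(=O)O | intermediate
8 | methyl (2S)-3-(benzyloxy)-2-methoxypropanoate | CO[C@@H](COCc1ccccc1)C(=O)OC | intermediate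
9 | (2S)-3-(benzyloxy)-N,2-dimethoxy-N-methylpropanamide | CO[C@@H](COCc1ccccc1)C(=O)N(C)OC | intermediate
10 | (3S)-4-(benzyloxy)-3-methoxybutan-2-one | CO[C@@H](COCc1ccccc1)C(C)=O | intermediate
11 | [3-(furan-3-yl)propyl]magnesium bromide | Br[Mg]CCCc1ccoc1 | intermediate
12 | bromomagnesium (2S,3S)-1-(benzyloxy)-6-(furan-3-yl)-2-methoxy-3-methylhexan-3-olate | CO[C@@H](COCc1ccccc1)[C@@](C)(O[Mg]Br)CCCc1ccoc1 | intermediate
13 | {[(2S,3S)-1-(benzyloxy)-6-(furan-3-yl)-2-methoxy-3-methylhexan-3-yl]oxy}triethylsilane | CO[C@@H](COCc1ccccc1)[C@@](C)(O[Si](CC)(CC)CC)CCCc1ccoc1 | intermediate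
14 | (2S,3S)-6-(furan-3-yl)-2-methoxy-3-methyl-3-[(triethylsilyl)oxy]hexan-1-ol | CO[C@@H](CO)[C@@](C)(O[Si](CC)(CC)CC)CCCc1ccoc1 | intermediate
15 | (2R,3S)-6-(furan-3-yl)-2-methoxy-3-methyl-3-[(triethylsilyl)oxy]hexanal | CO[C@@H](C=O)[C@@](C)(O[Si](CC)(CC)CC)CCCc1ccoc1 | intermediate
16 | (E)-1-bromoprop-1-ene | C/C=C/Br | starting material
17 | (E)-prop-1-enyllithium | C/C=C/[Li] | intermediate
18 | (E)-prop-1-enylmagnesium bromide | C/C=C/[Mg]Br | intermediate
19 | (2E,4R,5S,6S)-9-(furan-3-yl)-5-methoxy-6-methyl-6-[(triethylsilyl)oxy]non-2-en-4-ol | C/C=C/[C@@H](O)[C@H](OC)[C@@](C)(O[Si](CC)(CC)CC)CCCc1ccoc1 | intermediate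
20 | 3-{(4S,5S,6R,7E)-6-[(1-ethoxyethenyl)oxy]-5-methoxy-4-methyl-4-[(triethylsilyl)oxy]non-7-en-1-yl}furan | C/C=C/[C@@H](OC(=C)OCC)[C@H](OC)[C@@](C)(O[Si](CC)(CC)CC)CCCc1ccoc1 | intermediate
21 | ethyl (3S,4E,6S,7S)-10-(furan-3-yl)-6-methoxy-3,7-dimethyl-7-[(triethylsilyl)oxy]dec-4-enoate | CO[C@@H](/C=C/[C@@H](C)CC(=O)OCC)[C@@](C)(O[Si](CC)(CC)CC)CCCc1ccoc1 | intermediate
22 | (3S,4E,6S,7S)-10-(furan-3-yl)-6-methoxy-3,7-dimethyl-7-[(triethylsilyl)oxy]dec-4-enal | CO[C@@H](/C=C/[C@@H](C)CC=O)[C@@](C)(O[Si](CC)(CC)CC)CCCc1ccoc1 | intermediate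
23 | 3-{(4S,5S,6E,8S)-5,11-dimethoxy-4,8-dimethyl-4-[(triethylsilyl)oxy]undeca-6,10-dien-1-yl}furan (10E/10Z mixture) | CO[C@@H](/C=C/[C@@H](C)CC=COC)[C@@](C)(O[Si](CC)(CC)CC)CCCc1ccoc1 | intermediate
24 | (4S,5E,7S,8S)-11-(furan-3-yl)-8-hydroxy-7-methoxy-4,8-dimethylundec-5-enal | CO[C@@H](/C=C/[C@@H](C)CCC=O)[C@@](C)(O)CCCc1ccoc1 | intermediate
25 | (4S,5S,6E,8S,11Z)-1-(furan-3-yl)-12-iodo-5-methoxy-4,8-dimethyltrideca-6,11-dien-4-ol | CO[C@@H](/C=C/[C@@H](C)CC/C=C(/C)I)[C@@](C)(O)CCCc1ccoc1 | intermediate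
26 | methyl (2S)-oxirane-2-carboxylate | COC(=O)[C@@H]1CO1 | starting material
27 | lithium (4S,5S,6E,8S,11E)-1-(furan-3-yl)-12-lithio-5-methoxy-4,8-dimethyltrideca-6,11-dien-4-olate | CO[C@@H](/C=C/[C@@H](C)CC/C=C(/C)[Li])[C@@](C)(O[Li])CCCc1ccoc1 | intermediate
28 | bromomagnesium (4S,5S,6E,8S,11Z)-12-(bromomagnesio)-1-(furan-3-yl)-5-methoxy-4,8-dimethyltrideca-6,11-dien-4-olate | CO[C@@H](/C=C/[C@@H](C)CC/C=C(/C)[Mg]Br)[C@@](C)(O[Mg]Br)CCCc1ccoc1 | intermediate
29 | methyl (2S,4Z,8S,9E,11S,12S)-15-(furan-3-yl)-2,12-dihydroxy-11-methoxy-4,8,12-trimethylpentadeca-4,9-dienoate | CO[C@@H](/C=C/[C@@H](C)CC/C=C(/C)C[C@H](O)C(=O)OC)[C@@](C)(O)CCCc1ccoc1 | intermediate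
30 | methyl (2S,4Z,8S,9E,11S,12S)-15-(furan-3-yl)-12-hydroxy-11-methoxy-4,8,12-trimethyl-2-(propanoyloxy)pentadeca-4,9-dienoate | CO[C@@H](/C=C/[C@@H](C)CC/C=C(/C)C[C@H](OC(=O)CC)C(=O)OC)[C@@](C)(O)CCCc1ccoc1 | intermediate
31 | (5S)-5-[(2Z,6S,7E,9S,10S)-13-(furan-3-yl)-10-hydroxy-9-methoxy-2,6,10-trimethyltrideca-2,7-dien-1-yl]-4-hydroxy-3-methylfuran-2(5H)-one (CNP0305089.2) | CO[C@@H](/C=C/[C@@H](C)CC/C=C(/C)C[C@@H]1OC(=O)C(C)=C1O)[C@@](C)(O)CCCc1ccoc1 | target

## Step count and risks

Total step count: 16. Longest linear sequence: 14 steps (steps 3–16, from O-benzyl-L-serine 6 to 31); steps 1–2 make the side-chain bromide 5.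

The three steps most likely to fail:

Step 9 (facial selectivity and E-purity of the alkenylation). The fallback sets out from 15. Chelation-controlled addition of MeC≡CMgBr with MgBr2·OEt2 gives the propargylic alcohol (4R,5S,6S)-9-(furan-3-yl)-5-methoxy-6-methyl-6-[(triethylsilyl)oxy]non-2-yn-4-ol F1, which is separated from its C4 epimer by chromatography. Trans-reduction with NaAlH2(OCH2CH2OMe)2 in THF (hydroalumination directed by the propargylic alkoxide) then gives a geometrically pure E-alkene, and the route is rejoined at 19.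

Step 13 (yield and Z/E ratio of the iodo-olefination). The fallback sets out from 24. Ramirez olefination (CBr4, PPh3, CH2Cl2, 0 °C) gives the dibromoalkene (4S,5S,6E,8S)-12,12-dibromo-1-(furan-3-yl)-5-methoxy-4,8-dimethyldodeca-6,11-dien-4-ol F2. Negishi coupling with MeZnCl catalysed by PdCl2(DPEphos) replaces only the bromine trans to the chain and gives the bromoalkene (4S,5S,6E,8S,11Z)-12-bromo-1-(furan-3-yl)-5-methoxy-4,8-dimethyltrideca-6,11-dien-4-ol F3. Br–Li exchange with t-BuLi then gives the vinyllithium, and the route is rejoined at 27.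

Step 14 (copper-catalysed opening of an ester-bearing epoxide by a hindered alkenyl Grignard reagent). The fallback sets out from 26 and from the alkenyl Grignard reagent 28. Saponification of 26 with LiOH gives lithium (2S)-oxirane-2-carboxylate F4, whose carboxylate cannot undergo 1,2-addition. Reagent 28 with CuBr·SMe2 opens it at CH2 to give the hydroxy acid (2S,4Z,8S,9E,11S,12S)-15-(furan-3-yl)-2,12-dihydroxy-11-methoxy-4,8,12-trimethylpentadeca-4,9-dienoic acid F5. Esterification with Me3SiCHN2 in MeOH/toluene rejoins the route at 29.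

## Further compounds

F1 | step 9 | (4R,5S,6S)-9-(furan-3-yl)-5-methoxy-6-methyl-6-[(triethylsilyl)oxy]non-2-yn-4-ol | CC#C[C@@H](O)[C@H](OC)[C@@](C)(O[Si](CC)(CC)CC)CCCc1ccoc1
F2 | step 13 | (4S,5S,6E,8S)-12,12-dibromo-1-(furan-3-yl)-5-methoxy-4,8-dimethyldodeca-6,11-dien-4-ol | CO[C@@H](/C=C/[C@@H](C)CCC=C(Br)Br)[C@@](C)(O)CCCc1ccoc1
F3 | step 13 | (4S,5S,6E,8S,11Z)-12-bromo-1-(furan-3-yl)-5-methoxy-4,8-dimethyltrideca-6,11-dien-4-ol | CO[C@@H](/C=C/[C@@H](C)CC/C=C(/C)Br)[C@@](C)(O)CCCc1ccoc1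
F4 | step 14 | lithium (2S)-oxirane-2-carboxylate | [Li+].[O-]C(=O)[C@@H]1CO1
F5 | step 14 | (2S,4Z,8S,9E,11S,12S)-15-(furan-3-yl)-2,12-dihydroxy-11-methoxy-4,8,12-trimethylpentadeca-4,9-dienoic acid | CO[C@@H](/C=C/[C@@H](C)CC/C=C(/C)C[C@H](O)C(=O)O)[C@@](C)(O)CCCc1ccoc1
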